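## Retrosynthetic overview

- **Numbering.** C1 is the ring ketone next to the carbinol, C2 the acyl-bearing carbon, C3 the enol carbon, C4 and C5 the two CH2 groups, and C6 the (S)-carbinol carbon.
- **Late disconnections.** The C6 acetate and the C2–acyl bond come off last. The acyl bond is made by O-acylation and O-to-C acyl shift of a 4-acetoxycyclohexane-1,3-dione with (E)-hexadec-14-enoic acid. The acid comes from 1,12-dibromododecane, propynyllithium and CO2, followed by a trans-selective alkyne reduction.
- **Key disconnection.** C4–C5 and C1–C6 are cut together. In the forward direction this is a rhodium-catalysed two-carbon ring expansion (formal [4+2]) of 3-ethoxycyclobut-2-enone (C1 to C4) by vinyl acetate (C5–C6).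
- **Enabling feature.** O=C1–C2=C3–O with C4H2 is a vinylogous acid that a C1–C4 bond folds into a strained four-membered ring, and C6 carries oxygen next to C1, so C5=C6 is an enol ester. Both new bonds join carbons of like polarity (C4/C5 both donors, C1/C6 both acceptors), so a metal insertion is used rather than an ionic annulation.
- **Ring order.** The cyclobutenone is made first ([2+2] of ketene and ethoxyacetylene). It is then expanded to the only ring of the target.

Key step: step 2

Assumption: the beta-triketones are rapidly interconverting enol tautomers and are written in the tautomer drawn for the target; DTBM-SEGPHOS is defined as the ligand enantiomer that leads to (S) at C6.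

## Route

Step 1
Reactants: 1 ethoxyacetylene; 2 acetyl chloride
Product: 4 3-ethoxycyclobut-2-en-1-one, via ketene 3 (not isolated)
Conditions: Et3N, Et2O, 0 °C to reflux, slow addition of 2
Reagents that add atoms: none
Why: Thermal [2+2] cycloaddition of a ketene (from dehydrochlorination of 2) to an ynol ether, in which the nucleophilic CH terminus of 1 attacks the ketene carbonyl carbon and so fixes the 3-ethoxy regiochemistry; no stereocenter is formed.

Step 2
Reactants: 4 3-ethoxycyclobut-2-en-1-one; 5 vinyl acetate
Product: 8 (S)-6-acetoxy-3-ethoxycyclohex-2-en-1-one, via rhodacyclopentenone 6 (not isolated), via seven-membered rhodacycle 7 (not isolated)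
Conditions: [Rh(cod)2]BF4 (5 mol %), DTBM-SEGPHOS (6 mol %, the enantiomer that delivers (S)-8), 5 (5 equiv), 1,2-dichloroethane, 50 °C, slow addition of 4
Reagents that add atoms: none
Why: Proposed new method: monovalent rhodium inserts into the strained acyl–CH2 bond C1–C4 of 4 to give the trivalent rhodacyclopentenone 6 (the sigma form of an eta-4 vinylketene complex), vinyl acetate inserts into its Rh–CH2 bond so that C4 bonds to the CH2 terminus C5 and rhodium moves to the acetoxy-bearing C6 (7), and acyl–alkyl reductive elimination joins C1 to C6 and returns monovalent rhodium. The closest known reaction types are the rhodium- and ruthenium-catalysed ring-opening coupling of cyclobutenones with strained alkenes to cyclohexenones, the nickel-catalysed cyclobutenone–alkyne [4+2] and the enantioselective rhodium cut-and-sew carboacylation of tethered alkenes by benzocyclobutenones and cyclobutanones, so that only the untethered enol ester partner is new. The six-membered ring closes by C(acyl)–C(sp3) reductive elimination from the seven-membered rhodacycle 7, a formal [4+2] that is driven by the release of the four-ring strain. C6, the only new stereocenter, is set at the migratory insertion by the face of 5 that the chiral pocket of the C2-symmetric bisphosphine leaves open and is carried with retention through the reductive elimination. The step needs regioselective insertion (C4 to CH2, metal to CH–OAc), which the enol ester secures through chelation of its carbonyl oxygen and the electronic preference for an alpha-acyloxyalkyl–metal bond, the bias that makes hydroformylation of vinyl acetate branched-selective and that also keeps the acetate out of reach of beta-elimination, and it needs cleavage of C1–C4 instead of C1–C2, which the weaker acyl–sp3 bond of the cyclobutenone secures. Beta-hydride elimination, decarbonylation and dimerisation of the ring-opened ketene are held back by the chelate, the bulky ligand, the moderate temperature, the excess of 5 and the slow addition of 4.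

Step 3
Reactants: 8 (S)-6-acetoxy-3-ethoxycyclohex-2-en-1-one
Product: 9 (S)-4-acetoxycyclohexane-1,3-dione
Conditions: 1 M HCl, THF, 0 °C to rt
Reagents that add atoms: water, O
Why: Acid-catalysed hydrolysis of a vinylogous ester (addition–elimination at C3) should be much faster than hydrolysis of the secondary acetate, and it does not touch the C6–O bond or its configuration.

Step 4
Reactants: 10 1,12-dibromododecane; 11 1-propynyllithium
Product: 12 15-bromopentadec-2-yne
Conditions: 10 (3 equiv), THF/DMPU, −78 °C to rt
Reagents that add atoms: none
Why: SN2 alkylation of a lithium acetylide by a primary bromide in a dipolar cosolvent, with the excess of the symmetrical dibromide (recoverable) holding the reaction at the mono-substitution stage.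

Step 5
Reactants: 12 15-bromopentadec-2-yne
Product: 14 hexadec-14-ynoic acid, via Grignard reagent 13 (not isolated)
Conditions: Mg, THF, reflux; CO2 (solid), −78 °C to rt; 1 M HCl
Reagents that add atoms: carbon dioxide, O=C=O
Why: Grignard formation and carboxylation add the missing carboxyl carbon, and the internal alkyne is inert to both operations.

Step 6
Reactants: 14 hexadec-14-ynoic acid
Product: 15 (E)-hexadec-14-enoic acid
Conditions: Li, NH3(l)/THF, t-BuOH, −33 °C; NH4Cl
Reagents that add atoms: none
Why: Dissolving-metal (Birch-type) reduction of an internal alkyne passes through the more stable trans vinyl radical and anion and should give the E alkene, while the carboxylate is not reduced.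

Step 7
Reactants: 9 (S)-4-acetoxycyclohexane-1,3-dione; 15 (E)-hexadec-14-enoic acid
Product: 17 (1S)-3-[(E)-hexadec-14-enoyl]-4-hydroxy-2-oxocyclohex-3-en-1-yl acetate, via enol ester 16 (not isolated)
Conditions: DCC, DMAP, CH2Cl2, 0 °C to rt
Reagents that add atoms: none
Why: Steglich-type O-acylation of the enol followed by DMAP-catalysed O-to-C acyl migration, the standard entry to 2-acylcyclohexane-1,3-diones; both regioisomeric enol esters converge on C2, and C6 is untouched because the dione reacts as its enolate.

Step 8
Reactants: 17 (1S)-3-[(E)-hexadec-14-enoyl]-4-hydroxy-2-oxocyclohex-3-en-1-yl acetate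
Product: 18 (6S)-2-[(E)-hexadec-14-enoyl]-3,6-dihydroxycyclohex-2-en-1-one (target)
Conditions: K2CO3, MeOH, 0 °C; 1 M HCl to pH 4
Reagents that add atoms: none
Why: Base-catalysed transesterification removes the secondary acetate while the triketone sits as its delocalised enolate, which lowers the acidity of the C6–H bond and should protect against epimerisation and retro-Claisen cleavage.

## Compound list

1 | ethoxyacetylene | CCOC#C | starting material
2 | acetyl chloride | CC(=O)Cl | starting material
3 | ketene (not isolated) | C=C=O | intermediate
4 | 3-ethoxycyclobut-2-en-1-one | CCOC1=CC(=O)C1 | intermediate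
5 | vinyl acetate | C=COC(C)=O | starting material
6 | rhodacyclopentenone, ligands omitted (not isolated) | CCOC1=CC(=O)[Rh]C1 | intermediate
7 | seven-membered rhodacycle, ligands omitted (not isolated) | CCOC1=CC(=O)[Rh][C@@H](OC(C)=O)CC1 | intermediate
8 | (S)-6-acetoxy-3-ethoxycyclohex-2-en-1-one | CCOC1=CC(=O)[C@@H](OC(C)=O)CC1 | intermediate
9 | (S)-4-acetoxycyclohexane-1,3-dione | CC(=O)O[C@H]1CCC(=O)CC1=O | intermediate
10 | 1,12-dibromododecane | BrCCCCCCCCCCCCBr | starting material
11 | 1-propynyllithium | [Li]C#CC | starting material
12 | 15-bromopentadec-2-yne | CC#CCCCCCCCCCCCCBr | intermediate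
13 | pentadec-13-yn-1-ylmagnesium bromide (not isolated) | CC#CCCCCCCCCCCCC[Mg]Br | intermediate
14 | hexadec-14-ynoic acid | CC#CCCCCCCCCCCCCC(=O)O | intermediate
15 | (E)-hexadec-14-enoic acid | C/C=C/CCCCCCCCCCCCC(=O)O | intermediate
16 | (4S)-4-acetoxy-3-oxocyclohex-1-en-1-yl (E)-hexadec-14-enoate, one of two converging enol esters (not isolated) | C/C=C/CCCCCCCCCCCCC(=O)OC1=CC(=O)[C@@H](OC(C)=O)CC1 | intermediate
17 | (1S)-3-[(E)-hexadec-14-enoyl]-4-hydroxy-2-oxocyclohex-3-en-1-yl acetate | C/C=C/CCCCCCCCCCCCC(=O)C1=C(O)CC[C@H](OC(C)=O)C1=O | intermediate
18 | (6S)-2-[(E)-hexadec-14-enoyl]-3,6-dihydroxycyclohex-2-en-1-one | C/C=C/CCCCCCCCCCCCC(=O)C1=C(O)CC[C@H](O)C1=O | target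

## Step count and risks

Total step count: 8.
Longest linear sequence: 5 steps (1, 2, 3, 7, 8). The chain branch 4, 5, 6, 7, 8 is equally long.

**Step 2.**
- What may go wrong:
  - beta-hydride elimination from the rhodacycle
  - decarbonylation
  - dimerisation of the ring-opened ketene
  - reversed insertion regiochemistry
  - poor facial selectivity on the enol ester
- Fallback (known chemistry): the C6–O bond is made on a preformed six-membered ring and the enantiomers are separated enzymatically. It sets out from vinyl acetate 5, now the irreversible acyl donor, and comes back at 8.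
  - Purchased 3-ethoxycyclohex-2-en-1-one F1 is deprotonated at the alpha-prime position (LiN(iPr)2, THF, −78 °C).
  - The enolate is oxidised with 3-phenyl-2-(phenylsulfonyl)oxaziridine to racemic 3-ethoxy-6-hydroxycyclohex-2-en-1-one F2.
  - Burkholderia cepacia lipase and 5 in MTBE should, by the empirical size rule for secondary alcohols, acetylate the (R)-alcohol to (R)-6-acetoxy-3-ethoxycyclohex-2-en-1-one F3. This leaves (S)-3-ethoxy-6-hydroxycyclohex-2-en-1-one F4.
  - After separation, F4 is acetylated with acetyl chloride 2 and pyridine to 8.

**Step 1.**
- What may go wrong: self-condensation of the unsubstituted ketene and amine-promoted side acylations may outrun the cycloaddition.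
- Fallback: a more electrophilic ketene is used and the halogens are removed afterwards. It sets out from ethoxyacetylene 1 and comes back at 4.
  - Dichloroketene F5 is made in the flask from trichloroacetyl chloride and Zn in Et2O.
  - F5 adds to 1 to give 4,4-dichloro-3-ethoxycyclobut-2-en-1-one F6.
  - Zn, AcOH and TMEDA in EtOH remove both chlorines to give 4.

**Step 8.**
- What may go wrong: base-induced enolisation at the carbinol carbon (loss of configuration), alpha-ketol transposition or retro-Claisen cleavage during ester removal.
- Fallback: the protecting group is exchanged early, so that the last step is a fluoride cleavage under non-basic conditions. It sets out from 8 and comes back at 18.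
  - K2CO3 in MeOH at 0 °C gives (S)-3-ethoxy-6-hydroxycyclohex-2-en-1-one F4, the compound also met in the fallback to step 2.
  - TBSCl and imidazole give (S)-6-[(tert-butyldimethylsilyl)oxy]-3-ethoxycyclohex-2-en-1-one F7.
  - LiOH in THF/H2O, then adjustment to pH 5, gives (S)-4-[(tert-butyldimethylsilyl)oxy]cyclohexane-1,3-dione F8.
  - DCC and DMAP with acid 15 give (6S)-6-[(tert-butyldimethylsilyl)oxy]-2-[(E)-hexadec-14-enoyl]-3-hydroxycyclohex-2-en-1-one F9.
  - HF·pyridine in THF at 0 °C gives 18.

## Further compounds

F1 | step 2 | 3-ethoxycyclohex-2-en-1-one (purchased) | CCOC1=CC(=O)CCC1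
F2 | step 2 | racemic 3-ethoxy-6-hydroxycyclohex-2-en-1-one | CCOC1=CC(=O)C(O)CC1
F3 | step 2 | (R)-6-acetoxy-3-ethoxycyclohex-2-en-1-one | CCOC1=CC(=O)[C@H](OC(C)=O)CC1
F4 | step 2 | (S)-3-ethoxy-6-hydroxycyclohex-2-en-1-one | CCOC1=CC(=O)[C@@H](O)CC1
F5 | step 1 | dichloroketene | ClC(Cl)=C=O
F6 | step 1 | 4,4-dichloro-3-ethoxycyclobut-2-en-1-one | CCOC1=CC(=O)C1(Cl)Cl
F7 | step 8 | (S)-6-[(tert-butyldimethylsilyl)oxy]-3-ethoxycyclohex-2-en-1-one | CCOC1=CC(=O)[C@@H](O[Si](C)(C)C(C)(C)C)CC1
F8 | step 8 | (S)-4-[(tert-butyldimethylsilyl)oxy]cyclohexane-1,3-dione | CC(C)(C)[Si](C)(C)O[C@H]1CCC(=O)CC1=O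
F9 | step 8 | (6S)-6-[(tert-butyldimethylsilyl)oxy]-2-[(E)-hexadec-14-enoyl]-3-hydroxycyclohex-2-en-1-one | C/C=C/CCCCCCCCCCCCC(=O)C1=C(O)CC[C@H](O[Si](C)(C)C(C)(C)C)C1=O
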